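**Assumption:** the target is the cis-(5S,8R) isomer defined by the given SMILES, and the 4-pyranone converts to the N-methoxy-4-pyridone with MeONH2 by ring-opening and recyclisation.

## Retrosynthetic overview
1. The N-methoxy-4-pyridone comes from the fused 4-pyranone by O→N exchange with MeONH2. The pyranone comes from a 1,3,5-triketone by acid cyclodehydration.
2. The triketone comes from the 1,3-diketone by γ-acylation. The diketone comes from an intramolecular Claisen condensation of a keto-ester, which closes the carbocycle (C4a–C8a bond).
3. The keto-ester comes from a Carroll rearrangement, a [3,3]-sigmatropic step, of an E-allylic alcohol with methyl 4-methoxyacetoacetate. This forms the C4a–C5 bond and transfers the carbinol chirality to C5.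
4. The allylic alcohol comes from L-tartrate acetonide by mono-reduction, oxidation, E-selective Julia–Kocienski olefination, acetonide removal and O-methylation. The C8 centre is the tartrate centre itself, and C5 is controlled by the adjacent tartrate carbinol.
5. Ring order: carbocycle first (Step 10), then pyranone (Step 12), then pyridone (Step 13).

## Route

**Step 1**
Reactants: 1 (6-bromohexyl)benzene; 2 1-phenyl-1H-tetrazole-5-thiol
Product: 3 1-phenyl-5-[(6-phenylhexyl)sulfanyl]-1H-tetrazole
Conditions: K2CO3, acetone, reflux
Reagents that add atoms: none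
Why: thiolate SN2 displacement of the primary bromide builds the Julia reagent, which supplies the (CH2)5Ph chain with one extra carbon (C5) for the alkene.

**Step 2**
Reactants: 3
Product: 4 1-phenyl-5-[(6-phenylhexyl)sulfonyl]-1H-tetrazole
Conditions: 30% H2O2, (NH4)6Mo7O24·4H2O, EtOH, 0 °C→rt
Reagents that add atoms: hydrogen peroxide, OO
Why: Mo-catalysed sulfide-to-sulfone oxidation gives the PT-sulfone for Julia–Kocienski olefination.

**Step 3**
Reactants: 5 dimethyl 2,3-O-isopropylidene-L-tartrate
Product: 6 methyl (4R,5S)-5-(hydroxymethyl)-2,2-dimethyl-1,3-dioxolane-4-carboxylate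
Conditions: NaBH4 (0.6 equiv), MeOH, 0 °C
Reagents that add atoms: none
Why: substoichiometric borohydride reduces one ester of the C2-symmetric diester (chemoselective mono-reduction). Both stereocentres are untouched; the descriptor at the reduced-side carbon changes only because the CIP priorities change.

**Step 4**
Reactants: 6
Product: 7 methyl (4R,5R)-5-formyl-2,2-dimethyl-1,3-dioxolane-4-carboxylate
Conditions: (COCl)2, DMSO, CH2Cl2, −78 °C; then Et3N; crude product used at once
Reagents that add atoms: none
Why: Swern oxidation. The α-centre is a trans-dioxolane, and epimerisation would give the less stable cis isomer, so it is configurationally robust.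

**Step 5**
Reactants: 7; 4
Product: 8 methyl (4R,5S)-2,2-dimethyl-5-[(1E)-7-phenylhept-1-en-1-yl]-1,3-dioxolane-4-carboxylate
Conditions: KHMDS, DME, −60 °C→rt
Reagents that add atoms: none
Why: Julia–Kocienski olefination gives the E-alkene (≥9:1, Z isomer removable by chromatography). E geometry is required so that the Carroll chair transition state delivers the correct configuration at C5.

**Step 6**
Reactants: 8
Product: 9 methyl (2R,3S,4E)-2,3-dihydroxy-10-phenyldec-4-enoate
Conditions: 80% aq. AcOH, 50 °C
Reagents that add atoms: none
Why: acid hydrolysis of the acetonide frees the diol with no C–O bond cleavage at either stereocentre.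

**Step 7**
Reactants: 9
Product: 10 methyl (2R,3S,4E)-3-hydroxy-2-methoxy-10-phenyldec-4-enoate
Conditions: Ag2O, MeI, CH2Cl2, rt, dark
Reagents that add atoms: iodomethane, CI
Why: the α-hydroxy-ester OH is more acidic and is chelated by Ag+ together with the ester C=O, so it is methylated in preference to the allylic OH. This is a Williamson-type methylation, so no stereocentre is affected. The methylated carbon becomes C8 and the free allylic carbinol is C7.

**Step 8**
Reactants: 10; 11 methyl 4-methoxy-3-oxobutanoate
Product: 12 methyl (2R,3E,5R)-2,8-dimethoxy-7-oxo-5-(5-phenylpentyl)oct-3-enoate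
Conditions: xylenes, 140→170 °C, sealed tube, no base
Reagents that add atoms: none
Why: Carroll rearrangement. Transacylation (via the acylketene) gives the allyl β-keto ester, which undergoes ester-enol [3,3] shift and decarboxylation. The chair transition state, with the C8 branch equatorial and the alkene E, forms C4a–C5 and transfers the (3S)-carbinol chirality suprafacially to C5; the C8 centre is untouched. The descriptor at C5 is R here and becomes S after hydrogenation because the CIP priorities change.

**Step 9**
Reactants: 12
Product: 13 methyl (2R,5S)-2,8-dimethoxy-7-oxo-5-(5-phenylpentyl)octanoate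
Conditions: H2 (1 atm), PtO2, EtOAc, rt
Reagents that add atoms: none
Why: catalytic hydrogenation of the disubstituted alkene. PtO2 is chosen to avoid hydrogenolysis of the allylic OMe, and neither stereocentre is affected.

**Step 10**
Reactants: 13
Product: 14 (3S,6R)-6-methoxy-2-(2-methoxyacetyl)-3-(5-phenylpentyl)cyclohexan-1-one (chelated ring enol)
Conditions: t-BuOK (1.3 equiv), THF (0.02 M), 0 °C→rt; aq. NH4Cl
Reagents that add atoms: none
Why: intramolecular Claisen (Dieckmann-type) condensation. The ketone enolate at C4a (far more acidic than the α-OMe ester α-H) attacks the methyl ester through a 6-exo acyl substitution to form the carbocycle. The 1,3-diketone enolate drives the reaction, and C5 and C8 are not enolisable under these conditions.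

**Step 11**
Reactants: 14
Product: 15 (3S,6R)-6-methoxy-2-(2-methoxy-3-oxobutanoyl)-3-(5-phenylpentyl)cyclohexan-1-one (enol)
Conditions: NaH (1.1 equiv), THF, 0 °C; n-BuLi (1.1 equiv), −20 °C; EtOAc (3 equiv), −20→0 °C; aq. HCl
Reagents that add atoms: ethyl acetate, CCOC(C)=O (leaves an acetyl group)
Why: Weiler-type dianion acylation. The dianion forms at the unhindered CH2OMe terminus rather than at the hindered ring CH(OMe), and acylation gives the 1,3,5-triketone (the new stereocentre at C3 is epimerisable and irrelevant).

**Step 12**
Reactants: 15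
Product: 16 (5S,8R)-3,8-dimethoxy-2-methyl-5-(5-phenylpentyl)-5,6,7,8-tetrahydro-4H-chromen-4-one
Conditions: TsOH·H2O (0.2 equiv), toluene, 80 °C
Reagents that add atoms: none
Why: acid-catalysed cyclodehydration of a 1,3,5-triketone gives the 4-pyranone. C5 and C8 are untouched, and C8 is now benzylic-like and no longer α to a ketone.

**Step 13**
Reactants: 16
Product: 17 Waltherione H, (5S,8R)-1,3,8-trimethoxy-2-methyl-5-(5-phenylpentyl)-5,6,7,8-tetrahydroquinolin-4(1H)-one
Conditions: MeONH2·HCl (5 equiv), pyridine/EtOH 1:1, 85 °C
Reagents that add atoms: methoxyamine hydrochloride, CON.Cl (leaves the N–OMe)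
Why: methoxyamine adds conjugately to the pyranone at C2 or C8a, the ring opens, and the nitrogen recondenses with the other carbonyl with loss of water. This exchanges the ring O for N–OMe and gives the N-methoxy-4-pyridone.

## Compound list
1 | (6-bromohexyl)benzene | BrCCCCCCc1ccccc1 | starting material
2 | 1-phenyl-1H-tetrazole-5-thiol | Sc1nnnn1-c1ccccc1 | starting material
3 | 1-phenyl-5-[(6-phenylhexyl)sulfanyl]-1H-tetrazole | S(CCCCCCc1ccccc1)c1nnnn1-c1ccccc1 | intermediate
4 | 1-phenyl-5-[(6-phenylhexyl)sulfonyl]-1H-tetrazole | O=S(=O)(CCCCCCc1ccccc1)c1nnnn1-c1ccccc1 | intermediate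
5 | dimethyl (4R,5R)-2,2-dimethyl-1,3-dioxolane-4,5-dicarboxylate | COC(=O)[C@@H]1OC(C)(C)O[C@H]1C(=O)OC | starting material
6 | methyl (4R,5S)-5-(hydroxymethyl)-2,2-dimethyl-1,3-dioxolane-4-carboxylate | COC(=O)[C@@H]1OC(C)(C)O[C@H]1CO | intermediate
7 | methyl (4R,5R)-5-formyl-2,2-dimethyl-1,3-dioxolane-4-carboxylate | COC(=O)[C@@H]1OC(C)(C)O[C@H]1C=O | intermediate
8 | methyl (4R,5S)-2,2-dimethyl-5-[(1E)-7-phenylhept-1-en-1-yl]-1,3-dioxolane-4-carboxylate | COC(=O)[C@@H]1OC(C)(C)O[C@H]1/C=C/CCCCCc1ccccc1 | intermediate
9 | methyl (2R,3S,4E)-2,3-dihydroxy-10-phenyldec-4-enoate | COC(=O)[C@H](O)[C@@H](O)/C=C/CCCCCc1ccccc1 | intermediate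
10 | methyl (2R,3S,4E)-3-hydroxy-2-methoxy-10-phenyldec-4-enoate | COC(=O)[C@H](OC)[C@@H](O)/C=C/CCCCCc1ccccc1 | intermediate
11 | methyl 4-methoxy-3-oxobutanoate | COCC(=O)CC(=O)OC | starting material
12 | methyl (2R,3E,5R)-2,8-dimethoxy-7-oxo-5-(5-phenylpentyl)oct-3-enoate | COC(=O)[C@H](OC)/C=C/[C@H](CCCCCc1ccccc1)CC(=O)COC | intermediate
13 | methyl (2R,5S)-2,8-dimethoxy-7-oxo-5-(5-phenylpentyl)octanoate | COC(=O)[C@H](OC)CC[C@H](CCCCCc1ccccc1)CC(=O)COC | intermediate
14 | (3S,6R)-6-methoxy-2-(2-methoxyacetyl)-3-(5-phenylpentyl)cyclohexan-1-one (ring-enol form) | COCC(=O)C1=C(O)[C@H](OC)CC[C@@H]1CCCCCc1ccccc1 | intermediate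
15 | (3S,6R)-6-methoxy-2-(2-methoxy-3-oxobutanoyl)-3-(5-phenylpentyl)cyclohexan-1-one (enol form) | CC(=O)C(OC)C(=O)C1=C(O)[C@H](OC)CC[C@@H]1CCCCCc1ccccc1 | intermediate
16 | (5S,8R)-3,8-dimethoxy-2-methyl-5-(5-phenylpentyl)-5,6,7,8-tetrahydro-4H-chromen-4-one | COc1c(C)oc2c(c1=O)[C@@H](CCCCCc1ccccc1)CC[C@H]2OC | intermediate
17 | Waltherione H | COc1c(C)n(OC)c2c(c1=O)[C@@H](CCCCCc1ccccc1)CC[C@H]2OC | target

## Totals
Total steps: 13, of which Steps 1–2 prepare the olefination reagent. Longest linear sequence: 11 steps (Steps 3–13 from commercial 5).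

## Three steps most likely to fail
1. **Step 7, regioselective O-methylation.** It could give a mixture of C2- and C3-methyl ethers.
   Fallback (different approach): start from dimethyl D-tartrate acetonide and use a Z-selective Wittig (from the phosphonium salt of 1) in Step 5 instead of the Julia reaction. In Step 7, convert the resulting (2S,3R,Z)-diol to its cyclic sulfate, open it with MeOH at the α-carbon with inversion, and hydrolyse the sulfate. This gives the (2R,3R,Z)-allylic alcohol, whose Carroll rearrangement delivers the same (5S,8R) product.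
2. **Step 11, dianion γ-acylation.** The dianion could form at the ring CH(OMe) or epimerise C8.
   Fallback (different approach): O-acetylate the enol of 14 (AcCl, pyridine). Then treat with t-BuOK, so that the only enolisable site is CH2OMe, and an intramolecular Baker–Venkataraman-type O→C acyl transfer gives triketone 15.
3. **Step 13, pyranone to N-methoxypyridone.** Methoxyamine is a weak nucleophile and the conversion may stall or give the oxime.
   Fallback (different approach): treat 16 with NH2OH·HCl/pyridine to give the N-hydroxypyridone, then O-methylate the N–OH with MeI/K2CO3 to reach 17.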